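**Retrosynthetic overview**

1. Target ⇐ reagent-controlled ketone reduction at C1 of a ten-membered keto-lactone; the γ-lactone is closed last from the C6 hydroxyl and the acrylate ester.
2. Ten-membered ring ⇐ ring expansion: Grob-type epoxy-alkoxide fragmentation of the C1–C5 bond of a five–seven fused chromium alkoxide, itself made in the same flask by intramolecular Nozaki–Hiyama–Kishi addition of a (Z)-alkenyl iodide to a cyclopentanone. The fragmentation creates the ring-cis C4=C5 olefin and frees the C15 alcohol.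
3. Spiro-epoxide ⇐ hydroxyl-directed epoxidation; C5–C6 bond ⇐ indium vinylogous Reformatsky reaction of 3-(bromomethyl)cyclopent-2-enone with a C6 aldehyde (Felkin control sets C6).
4. C7–C8 bond and both stereocentres ⇐ catalytic asymmetric chromium 2-(alkoxycarbonyl)allylation of (Z)-3-iodobut-2-enal with a Morita–Baylis–Hillman-derived allyl bromide; the C8 ester comes from (S)-2-methylbutanoic acid.
5. Ring order: cyclopentanone (bought) → seven-membered ring → ten-membered ring → γ-lactone.

Atom labels used below (germacrane numbering): C1 (carbinol), C2, C3, C4=C5, C6 (lactone O), C7, C8 (ester O), C9=C10, C11(=C13)–C12 lactone, C14 (methyl on C10), C15 (CH2OH on C4).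

Ligand L in step 5 is C2-symmetric 1,8-bis(4-isopropyl-4,5-dihydro-1,3-oxazol-2-yl)-3,6-diphenyl-9H-carbazole, used as the antipode that sends the allylchromium reagent to the Si face of enal 4.

**Route**

Step 1
Reactants: 1 but-2-yn-1-ol
Product: 3 (2Z)-3-iodobut-2-en-1-ol, via cyclic sodium alkenylalanate 2 (not isolated)
Conditions: Red-Al (NaAlH2(OCH2CH2OMe)2, 1.5 equiv), THF, 0 °C to rt; then I2 (1.5 equiv), THF, −78 to 0 °C
Reagents that add atoms: iodine, II
Why: trans-hydroalumination of the propargylic alkoxide (hydride to C-2 through the O–Al chelate) followed by iodinolysis of the C–Al bond with retention gives only the Z alkenyl iodide, the geometry that becomes the ring-cis C9=C10 bond.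

Step 2
Reactants: 3 (2Z)-3-iodobut-2-en-1-ol
Product: 4 (2Z)-3-iodobut-2-enal
Conditions: MnO2 (15 equiv), CH2Cl2, rt, dark
Reagents that add atoms: none
Why: neutral allylic alcohol oxidation with MnO2 gives the enal without touching the C–I bond or the olefin geometry.

Step 3
Reactants: 5 2,2-dimethoxyacetaldehyde; 6 methyl acrylate
Product: 7 methyl 3-hydroxy-4,4-dimethoxy-2-methylidenebutanoate (racemic)
Conditions: DABCO (0.5 equiv), 1,4-dioxane/H2O 1:1, rt, 48 h
Reagents that add atoms: none
Why: Morita–Baylis–Hillman reaction of an electron-poor aldehyde that works in water; the racemic carbinol centre is removed in step 4.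

Step 4
Reactants: 7 methyl 3-hydroxy-4,4-dimethoxy-2-methylidenebutanoate
Product: 8 methyl (2Z)-2-(bromomethyl)-4,4-dimethoxybut-2-enoate
Conditions: NBS (1.2 equiv), Me2S (1.3 equiv), CH2Cl2, 0 °C to rt
Reagents that add atoms: N-bromosuccinimide, O=C1CCC(=O)N1Br
Why: Corey–Kim-type activation of the allylic alcohol and SN2′ delivery of bromide give the transposed, thermodynamically preferred Z allyl bromide under neutral conditions that spare the acetal.

Step 5
Reactants: 4 (2Z)-3-iodobut-2-enal; 8 methyl (2Z)-2-(bromomethyl)-4,4-dimethoxybut-2-enoate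
Product: 10 methyl (3R,4S,5Z)-3-(dimethoxymethyl)-4-hydroxy-6-iodo-2-methylidenehept-5-enoate, via trimethylsilyl ether 9 (not isolated)
Conditions: CrCl2 (10 mol%), ligand L (12 mol%), Mn powder (2 equiv), Me3SiCl (1.5 equiv), THF, 0 °C; then citric acid, MeOH, 0 °C
Reagents that add atoms: none
Why: catalytic asymmetric Nozaki–Hiyama 2-(alkoxycarbonyl)allylation, in which the ester-chelated Z allylchromium adds through its γ-carbon in a chair transition state to give the syn C7/C8 relationship and the chiral ligand fixes the aldehyde face (C8), while the alkenyl iodide is inert without nickel.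

Step 6
Reactants: 10 methyl (3R,4S,5Z)-3-(dimethoxymethyl)-4-hydroxy-6-iodo-2-methylidenehept-5-enoate; 11 (2S)-2-methylbutanoic acid
Product: 12 methyl (3R,4S,5Z)-3-(dimethoxymethyl)-6-iodo-2-methylidene-4-{[(2S)-2-methylbutanoyl]oxy}hept-5-enoate
Conditions: 11 (1.5 equiv), DIC (1.6 equiv), DMAP (0.1 equiv), CH2Cl2, 0 °C to rt
Reagents that add atoms: none
Why: Steglich esterification at 0 °C with catalytic DMAP installs the natural acyl group without epimerising its α-centre and blocks lactonisation onto the C8 oxygen.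

Step 7
Reactants: 13 3-methylcyclopent-2-en-1-one
Product: 14 3-(bromomethyl)cyclopent-2-en-1-one
Conditions: NBS (1.05 equiv), AIBN (5 mol%), PhCF3, 80 °C
Reagents that add atoms: N-bromosuccinimide, O=C1CCC(=O)N1Br
Why: Wohl–Ziegler bromination at the γ-methyl group through the enone-stabilised allylic radical.

Step 8
Reactants: 12 methyl (3R,4S,5Z)-3-(dimethoxymethyl)-6-iodo-2-methylidene-4-{[(2S)-2-methylbutanoyl]oxy}hept-5-enoate; 14 3-(bromomethyl)cyclopent-2-en-1-one
Product: 16 methyl (3S,4S,5Z)-3-{(S)-hydroxy[(1R)-2-methylidene-5-oxocyclopentyl]methyl}-6-iodo-2-methylidene-4-{[(2S)-2-methylbutanoyl]oxy}hept-5-enoate, via aldehyde 15 (not isolated)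
Conditions: TFA/H2O 1:1, CH2Cl2, 0 °C, concentrate; then 14 (1.5 equiv), indium powder (In, 1.5 equiv), THF/H2O 1:1, rt
Reagents that add atoms: water, O
Why: acetal hydrolysis then a Barbier-type vinylogous Reformatsky reaction in which the allylindium reacts through the ring α-carbon (six-membered transition state) to form C5–C6 and the exocyclic methylene, while Felkin–Anh addition to the α-branched aldehyde, reinforced by 1,3-anti induction from the C8 acyloxy group, sets C6 as needed for the trans lactone; the ring stereocentre (anti epimer shown) is inconsequential because it becomes sp2 in step 10.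

Step 9
Reactants: 16 methyl (3S,4S,5Z)-3-{(S)-hydroxy[(1R)-2-methylidene-5-oxocyclopentyl]methyl}-6-iodo-2-methylidene-4-{[(2S)-2-methylbutanoyl]oxy}hept-5-enoate
Product: 17 methyl (3S,4S,5Z)-3-{(S)-hydroxy[(3S,4S)-5-oxo-1-oxaspiro[2.4]heptan-4-yl]methyl}-6-iodo-2-methylidene-4-{[(2S)-2-methylbutanoyl]oxy}hept-5-enoate
Conditions: VO(acac)2 (5 mol%), t-BuOOH (1.5 equiv, decane), CH2Cl2, 0 °C to rt
Reagents that add atoms: tert-butyl hydroperoxide, CC(C)(C)OO
Why: vanadium-catalysed hydroxyl-directed epoxidation of the homoallylic alcohol, in which the vanadium-bound C6 alkoxide delivers oxygen to the face of the exocyclic olefin that carries the C6 side chain, so the spiro centre is set with oxygen cis to C6 while the acrylate and iodoalkene are left alone.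

Step 10
Reactants: 17 methyl (3S,4S,5Z)-3-{(S)-hydroxy[(3S,4S)-5-oxo-1-oxaspiro[2.4]heptan-4-yl]methyl}-6-iodo-2-methylidene-4-{[(2S)-2-methylbutanoyl]oxy}hept-5-enoate
Product: 20 (3aR,4R,5Z,10E,11aR)-10-(hydroxymethyl)-6-methyl-3-methylidene-2,7-dioxo-2,3,3a,4,7,8,9,11a-octahydrocyclodeca[b]furan-4-yl (2S)-2-methylbutanoate, via chromium alkoxide 18 (not isolated), via ring-expanded hydroxy ester 19 (not isolated)
Conditions: CrCl2 (6 equiv), NiCl2 (2 mol%), degassed DMSO (5 mM), rt then 45 °C; aqueous work-up; then CSA (10 mol%), CH2Cl2, rt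
Reagents that add atoms: none
Why: Proposed new method: a Nozaki–Hiyama–Kishi ring closure driven on into a Grob-type fragmentation — zerovalent nickel inserts into the C–I bond, the alkenyl group passes to chromium and adds to the cyclopentanone carbonyl to give the five–seven fused tertiary chromium alkoxide 18, whose C1–C5 ring-fusion bond lies anti-periplanar to the C4–O bond of the spiro-epoxide (oxygen cis to C6), so alkoxide push and chromium Lewis-acid pull on the epoxide break C1–C5 to give the C1 enone, the ring-cis C4=C5 olefin and the C15 alkoxide in a ten-membered ring (19) with no new stereocentre, and acid then closes the trans γ-lactone; the closest known reactions are intramolecular Nozaki–Hiyama–Kishi additions to ketones and the Wharton/Holton epoxy-alkoxide fragmentation, which have not been run in tandem or used for a five-to-ten-membered ring expansion.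

Step 11
Reactants: 20 (3aR,4R,5Z,10E,11aR)-10-(hydroxymethyl)-6-methyl-3-methylidene-2,7-dioxo-2,3,3a,4,7,8,9,11a-octahydrocyclodeca[b]furan-4-yl (2S)-2-methylbutanoate
Product: 21 (3aR,4R,5Z,7S,10E,11aR)-7-hydroxy-10-(hydroxymethyl)-6-methyl-3-methylidene-2-oxo-2,3,3a,4,7,8,9,11a-octahydrocyclodeca[b]furan-4-yl (2S)-2-methylbutanoate
Conditions: (R)-2-methyl-CBS-oxazaborolidine (0.3 equiv), catecholborane (3 equiv), toluene/CH2Cl2, −78 to −40 °C; MeOH quench
Reagents that add atoms: none
Why: Corey–Bakshi–Shibata reduction in which the α-methyl alkenyl group acts as the large substituent, so the (R)-catalyst delivers hydride to give the (S)-carbinol at C1 under reagent control, and catecholborane at low temperature leaves the lactone, ester and exocyclic methylene untouched.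

**Compound list**

1 | but-2-yn-1-ol | CC#CCO | starting material
2 | cyclic sodium alkenylalanate (sodium 2,2-bis(2-methoxyethoxy)-3-methyl-2,5-dihydro-1,2-oxaaluminol-2-uide) | CC1=CCO[Al-]1(OCCOC)OCCOC.[Na+] | intermediate
3 | (2Z)-3-iodobut-2-en-1-ol | C/C(I)=C/CO | intermediate
4 | (2Z)-3-iodobut-2-enal | C/C(I)=C/C=O | intermediate
5 | 2,2-dimethoxyacetaldehyde | COC(OC)C=O | starting material
6 | methyl acrylate | C=CC(=O)OC | starting material
7 | methyl 3-hydroxy-4,4-dimethoxy-2-methylidenebutanoate (racemic) | COC(OC)C(O)C(=C)C(=O)OC | intermediate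
8 | methyl (2Z)-2-(bromomethyl)-4,4-dimethoxybut-2-enoate | COC(=O)/C(CBr)=C/C(OC)OC | intermediate
9 | trimethylsilyl ether of 10 | I/C(C)=C\[C@@H](O[Si](C)(C)C)[C@@H](C(=C)C(=O)OC)C(OC)OC | intermediate
10 | methyl (3R,4S,5Z)-3-(dimethoxymethyl)-4-hydroxy-6-iodo-2-methylidenehept-5-enoate | I/C(C)=C\[C@@H](O)[C@@H](C(=C)C(=O)OC)C(OC)OC | intermediate
11 | (2S)-2-methylbutanoic acid | CC[C@H](C)C(=O)O | starting material
12 | methyl (3R,4S,5Z)-3-(dimethoxymethyl)-6-iodo-2-methylidene-4-{[(2S)-2-methylbutanoyl]oxy}hept-5-enoate | I/C(C)=C\[C@@H](OC(=O)[C@@H](C)CC)[C@@H](C(=C)C(=O)OC)C(OC)OC | intermediate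
13 | 3-methylcyclopent-2-en-1-one | CC1=CC(=O)CC1 | starting material
14 | 3-(bromomethyl)cyclopent-2-en-1-one | BrCC1=CC(=O)CC1 | intermediate
15 | methyl (3R,4S,5Z)-3-formyl-6-iodo-2-methylidene-4-{[(2S)-2-methylbutanoyl]oxy}hept-5-enoate | I/C(C)=C\[C@@H](OC(=O)[C@@H](C)CC)[C@@H](C(=C)C(=O)OC)C=O | intermediate
16 | methyl (3S,4S,5Z)-3-{(S)-hydroxy[(1R)-2-methylidene-5-oxocyclopentyl]methyl}-6-iodo-2-methylidene-4-{[(2S)-2-methylbutanoyl]oxy}hept-5-enoate | I/C(C)=C\[C@@H](OC(=O)[C@@H](C)CC)[C@@H](C(=C)C(=O)OC)[C@H](O)[C@H]1C(=C)CCC1=O | intermediate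
17 | methyl (3S,4S,5Z)-3-{(S)-hydroxy[(3S,4S)-5-oxo-1-oxaspiro[2.4]heptan-4-yl]methyl}-6-iodo-2-methylidene-4-{[(2S)-2-methylbutanoyl]oxy}hept-5-enoate (epoxide oxygen cis to the side chain) | I/C(C)=C\[C@@H](OC(=O)[C@@H](C)CC)[C@@H](C(=C)C(=O)OC)[C@H](O)[C@H]1[C@]2(CO2)CCC1=O | intermediate
18 | dichlorochromium alkoxide of the spiro-epoxy five–seven fused tertiary alcohol formed by C1–C10 closure of 17 (configuration at the ring-fusion carbinol not defined) | CC1=C[C@@H](OC(=O)[C@@H](C)CC)[C@@H](C(=C)C(=O)OC)[C@H](O)[C@H]2[C@]3(CO3)CCC12O[Cr](Cl)Cl | intermediate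
19 | methyl 2-[(1S,2R,3E,8Z,10R)-2-hydroxy-4-(hydroxymethyl)-8-methyl-10-{[(2S)-2-methylbutanoyl]oxy}-7-oxocyclodeca-3,8-dien-1-yl]prop-2-enoate | O[C@@H]1/C=C(/CO)CCC(=O)/C(C)=C\[C@@H](OC(=O)[C@@H](C)CC)[C@H]1C(=C)C(=O)OC | intermediate
20 | (3aR,4R,5Z,10E,11aR)-10-(hydroxymethyl)-6-methyl-3-methylidene-2,7-dioxo-2,3,3a,4,7,8,9,11a-octahydrocyclodeca[b]furan-4-yl (2S)-2-methylbutanoate | C=C1C(=O)O[C@@H]2/C=C(/CO)CCC(=O)/C(C)=C\[C@@H](OC(=O)[C@@H](C)CC)[C@@H]12 | intermediate
21 | (3aR,4R,5Z,7S,10E,11aR)-7-hydroxy-10-(hydroxymethyl)-6-methyl-3-methylidene-2-oxo-2,3,3a,4,7,8,9,11a-octahydrocyclodeca[b]furan-4-yl (2S)-2-methylbutanoate (CNP0526758.1) | C=C1C(=O)O[C@@H]2/C=C(/CO)CC[C@H](O)/C(C)=C\[C@@H](OC(=O)[C@@H](C)CC)[C@@H]12 | target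

**Step count and risks**

Total steps: 11. Longest linear sequence: 8 (steps 1, 2, 5, 6, 8, 9, 10, 11; the branch 3, 4, 5, 6, 8, 9, 10, 11 is equally long).

Steps most likely to fail:

Step 10 (the proposed new ring expansion). The alkenylchromium may add too slowly to the ketone, may eliminate the allylic ester to an allene, or the chromium alkoxide may not fragment. The fallback sets out from 17 and comes back at 21, using known chemistry only. Luche reduction of the ketone of 17 (NaBH4, CeCl3·7H2O, MeOH, −78 °C) gives the C1 alcohol of 17 F4 (either C1 epimer serves). Potassium tert-butoxide in THF at −40 °C then triggers a Wharton-type epoxy-alkoxide Grob fragmentation of the monocyclic cyclopentanol (same anti-periplanar C1–C5/C4–O array, hence the same C4=C5 geometry), with lactonisation of the C6 alkoxide, to give the open-chain aldehyde lactone (1S,2Z)-3-iodo-1-{(2R,3S)-2-[(1E)-2-(hydroxymethyl)-5-oxopent-1-en-1-yl]-4-methylidene-5-oxooxolan-3-yl}but-2-en-1-yl (2S)-2-methylbutanoate F5. A conventional Nozaki–Hiyama–Kishi macrocyclisation of F5 (CrCl2, NiCl2 cat., DMSO, 2 mM) closes C1–C10 and gives 21 directly, together with the C1 epimer of 21 F6, which is removed by chromatography. This replaces ring expansion by ring opening and macrocyclisation and bypasses step 11.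

Step 8 (indium coupling). The free α-branched aldehyde 15 is fragile (epimerisation, loss of the β-acyloxy group), and the α-versus-γ regiochemistry and the Felkin selectivity are not guaranteed. The fallback sets out from 14 (with aldehyde 15 from 12) and comes back at 16. Compound 14 is converted with hexamethyldisilane and Pd(PPh3)4 (cat.) into the allylsilane 3-[(trimethylsilyl)methyl]cyclopent-2-en-1-one F3. F3 adds to 15 under BF3·OEt2 in CH2Cl2 at −78 °C in a Hosomi–Sakurai reaction (attack through the ring α-carbon, open transition state, same Felkin sense). This replaces aqueous Barbier chemistry by a Lewis-acid-mediated addition of an isolated nucleophile at low temperature.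

Step 5 (asymmetric chromium allylation). The γ-acetal bromide and the β-iodo enal are untested partners for this catalyst, so the enantioselectivity may be low. The fallback sets out from 4 and 8 and comes back at 12. A zinc Barbier reaction (Zn dust, THF/saturated aqueous NH4Cl, 0 °C) gives the racemic syn adduct, that is 10 together with the enantiomer of 10 F1. Esterification with 11 as in step 6 then gives 12 and the diastereomeric ester of the enantiomer F2, which are separated by preparative chromatography. The natural acid acts as the resolving agent, at the cost of half the material.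

Further compounds
F1 | step 5 | methyl (3S,4R,5Z)-3-(dimethoxymethyl)-4-hydroxy-6-iodo-2-methylidenehept-5-enoate (enantiomer of 10) | I/C(C)=C\[C@H](O)[C@H](C(=C)C(=O)OC)C(OC)OC
F2 | step 5 | methyl (3S,4R,5Z)-3-(dimethoxymethyl)-6-iodo-2-methylidene-4-{[(2S)-2-methylbutanoyl]oxy}hept-5-enoate (diastereomer of 12) | I/C(C)=C\[C@H](OC(=O)[C@@H](C)CC)[C@H](C(=C)C(=O)OC)C(OC)OC
F3 | step 8 | 3-[(trimethylsilyl)methyl]cyclopent-2-en-1-one | C[Si](C)(C)CC1=CC(=O)CC1
F4 | step 10 | C1 alcohol of 17 (ring ketone reduced, C1 configuration not defined) | I/C(C)=C\[C@@H](OC(=O)[C@@H](C)CC)[C@@H](C(=C)C(=O)OC)[C@H](O)[C@H]1[C@]2(CO2)CCC1O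
F5 | step 10 | (1S,2Z)-3-iodo-1-{(2R,3S)-2-[(1E)-2-(hydroxymethyl)-5-oxopent-1-en-1-yl]-4-methylidene-5-oxooxolan-3-yl}but-2-en-1-yl (2S)-2-methylbutanoate | C=C1C(=O)O[C@H](/C=C(/CO)CCC=O)[C@H]1[C@H](OC(=O)[C@@H](C)CC)/C=C(/C)I
F6 | step 10 | C1 epimer of 21 ((7R) in the cyclodeca[b]furan numbering) | C=C1C(=O)O[C@@H]2/C=C(/CO)CC[C@@H](O)/C(C)=C\[C@@H](OC(=O)[C@@H](C)CC)[C@@H]12
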